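In a closed, stirred vessel held at one temperature, 33 µM of free catalyst joins starting material to coupling partner, and target appears with some isomer of the product. I want to know how the share of target moves when the charge of starting material is changed and the other settings stay as they are.

| setting | oak | alder | Thursday's | Tuesday's | Friday's | Sunday's | Monday's |
|---|---|---|---|---|---|---|---|
| starting material | 4.8 × 10⁻⁴ M | 0.048 M | 8.0 × 10⁻⁴ M | 0.0025 M | 0.0080 M | 0.020 M | 0.060 M |
| coupling partner | 0.065 M | 0.065 M | 0.0650 M | 0.0650 M | 0.0650 M | 0.0650 M | 0.0650 M |
| free catalyst | 33 µM | 33 µM | 33 µM | 33 µM | 33 µM | 33 µM | 33 µM |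
| remark | run made earlier | run made earlier |  |  |  |  |  |
| time |  |  | 1.5 h | 1.5 h | 1.5 h | 1.5 h | 1.5 h |

| run | time / min | target / % | isomer of the product / % | starting material / % |
|---|---|---|---|---|
| oak | 8.00 | 0.6 | 0.2 | 99.4 |
| oak | 25.0 | 2.4 | 0.3 | 97.4 |
| oak | 40.0 | 3.2 | 0 | 92.5 |
| oak | 60.0 | 6.2 | 0 | 92.5 |
| oak | 90.0 | 9.9 | 2.0 | 87.4 |
| alder | 8.00 | 1.9 | 0 | 99.8 |
| alder | 25.0 | 1.9 | 1.6 | 97.2 |
| alder | 40.0 | 4.2 | 0.6 | 95.9 |
| alder | 60.0 | 6.0 | 1.9 | 93.2 |
| alder | 90.0 | 10.5 | 1.3 | 88.4 |

(each reading ± 1 percentage point)

- "hardly changes" means that all values lie within two and a half points (for a concentration: within two and a half percent of the largest)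

1. share of target in all that became target or isomer of the product for Thursday's, Tuesday's, Friday's, Sunday's, Monday's, in this order
2. the shape of the row from first to last (falls all the way / rises all the way / falls, then rises / rises, then falls / hardly changes)

I work with the fraction left, not the amount made: in a first-order loss (pseudo-first-order here, with catalyst and coupling partner counted as constant) the charge cancels from that fraction. The oak run reads 87.4% of its starting material left at 90.0 min, which gives 11.1 h. The alder run, with 100 times the charge, reads 88.4% left, which gives 12.2 h. Their mean, 11.7 h, is my reading of the time constant of the starting material: the time divided by the natural logarithm of one over the fraction left.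

The second way leaves those readings aside. The last readings of the oak run add up to 11.9% as target and isomer of the product, and those of the alder run to 11.8%. I take each from the whole and treat the remainder as the fraction left, which gives 11.8 h for oak and 11.9 h for alder. The two ways part most on oak, by 0.700 h, and I put that gap down to scatter, since the loss there is 13 percentage points, read with a scatter of 1 point. So target and isomer of the product account for what the starting material loses, within the scatter.

I therefore expect 88.0% of the starting material left at 1.5 h in each flask, and I take the share of target not to follow the charge. Pooling the last readings of both runs, I put the row flat at 86.1%. Monday's charge of 0.060 M stands above alder's, so that point is an extrapolation.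

The forecast gives 86% at each point and the shape "hardly changes", holding that “the ratio should not depend on starting material”. It rests on the same readings as mine, so our agreement is no check.

The flasks give 85.6%, 85.6%, 85.7%, 85.9% and 86.4%, and the shape is "hardly changes", as the forecast says.

    catalyst intermediate B ⇌ free catalyst + target (K = 1.50 M, k = 102 s⁻¹)
    starting material + free catalyst ⇌ catalyst intermediate A (K = 1.79 M⁻¹, k = 10.3 M⁻¹ s⁻¹)
    coupling partner + catalyst intermediate A → catalyst intermediate B (k = 6.49 M⁻¹ s⁻¹)
    target + free catalyst ⇌ isomer of the product + free catalyst, rate k4*[free catalyst]*[target] forward; the back reaction follows from the equilibrium constant (K = 0.960, k = 2.00 M⁻¹ s⁻¹)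

Thursday's flask leaves 88% of its starting material at 1.50 h, a time constant of 12.0 h beside my 11.7 h, while the turning of target into isomer of the product, by its forward rate, has a half-life of 2.9 h, which is a time constant of 4.21 h, shorter than that of the starting material and longer than the 1.5 h of the run. Monday's flask, with 91.0% of its catalyst free at 0.450 h against 99.9% on Thursday's, leaves 90% of its starting material at 1.50 h, a longer time constant of 13.8 h, and its share of target stands at 86.4%.

(The data were generated by integration from invented constants; scatter was added.)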